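The constants were drawn at random within sensible limits; the result is computed.

**The question.** A repeat of these runs starts with a choice: at which charge of X is Q worth sampling at the end, and at which does the material pass on to D?

in all of them: Z 1.20 equiv; J 10 mol%; time 2.0 h

| run | X |
|---|---|
| Monday's | 6.0 mM |
| Thursday's | 20 mM |
| Wednesday's | 60 mM |

    X + J ⇌ J + Q (K1 = 0.33, k1 = 0.13 M⁻¹ s⁻¹)
    Z + J + Q → J + D (k2 = 11 M⁻² s⁻¹)

* [Q] at the end for Monday's, Thursday's, Wednesday's, in this order
* the shape of the row from first to last (falls all the way / falls, then rises / rises, then falls / rises all the way / hardly changes)

- "hardly changes" means that all values lie within two and a half points (for a concentration: within two and a half percent of the largest)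
- run time (Monday's): 2.0 h

**Fall-back ratio.** Q has two exits. It returns to X at the back constant of the first step times J times Q, and it goes on to D at the second constant times Z times J times Q. Dividing the first rate by the second cancels J, Q and time. With Z as charged, Monday's flask gives 4.97: the number of times Q returns to X for each Q that goes on to D, the partition ratio of Q. Thursday's flask gives 1.49 and Wednesday's 0.497.

**The choice.** Monday's ratio stands above one, and the half-life of Q by the second step, 4.1 h, is longer than the run. So Monday's Q should approach the balance of the first step, a quarter of the X + Q pool, or 1.49 mM if the whole charge stayed in that pool. Wednesday's ratio lies below one, so that flask is the one to charge for D. In mM, Q is a fraction times the charge, and a larger charge raises the second factor while lowering the first. This reckoning by hand therefore expects a middle peak and points the sampling at Thursday's flask, but it gives no figure for Q in Thursday's flask or in Wednesday's.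

**The forecast.** It gives 1.17 mM, 2.35 mM and 1.15 mM, a row that rises, then falls, because “Q first rises with loading and then falls as the higher-concentration run nears depletion”. Its Monday's figure lies below the balance figure above.

**What stands.** The flasks end at 1.17 mM, 2.32 mM and 1.18 mM, a row that rises, then falls, within the margin of the forecast. In Monday's flask at 0.580 h, Q falls back 5.0 times faster than it goes on, which is the ratio of 4.97 with Z still at 98.7% of its charge at 1.00 h, and at 2.00 h D holds 4.61% of the X charged against 19.5% for Q. In Wednesday's flask the charged ratio of 0.497 stands under one, and at 2.00 h D holds 89.5% of the X charged and Q 1.97%.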